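## Analysis of the target

The target 15 is a macrocyclic diaryl ether with two benzene rings joined once through oxygen and once through an unbranched chain of fourteen methylene groups. Ring A carries the free hydroxyl at A1, the chain at A3 and the ether oxygen at A5. Ring B carries the ether oxygen at B1, hydroxyls at B2 and B4 and the chain at B6, and the chain runs from C1 on B6 to C14 on A3. The ring through O, B1, B6, C1–C14, A3, A4 and A5 has 20 members. There is no stereocenter, and a loop of this size is too mobile for planar chirality to persist, so no stereochemical relationship has to be set. The sensitive groups are the three free phenols: ring B is a 1,2,4-trioxygenated arene that oxidises easily in base and air, and ring A is a resorcinol-type ring with nucleophilic carbon positions. The synthesis is hard for two reasons: a 20-membered ring must close against oligomerisation, and the ether bond ends at B1, a carbon flanked by two ortho substituents on a very electron-rich ring, which is a poor site for substitution or for copper-mediated coupling. The route rests on the fact that the two hydroxyls of ring B sit ortho (B2) and para (B4) to B1. Acceptor groups at these positions activate ipso substitution at B1, and formyl groups there can afterwards be turned into hydroxyls by peracid oxidation. Ring A, taken as a free 5-alkylresorcinol, has two equivalent oxygens, so it needs no differentiation.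

## Retrosynthetic reasoning

**15 back to 13.** The C–O bonds B2–OH and B4–OH are traced back to C–C bonds to formyl carbons, so that 15 comes from the macrocyclic dialdehyde 13 through the bis-formate 14. Both positions are ortho or para to the ether oxygen, which is where aryl migration to a peroxide oxygen is favoured. Ring B is thereby electron-poor for as long as that is useful and electron-rich only at the end. The forward reaction must make the aryl group, not hydride, migrate twice, and it must spare ring A and its free hydroxyl. Alkaline peroxide is not suitable here, since neither formyl group has a free ortho or para hydroxyl, so a peracid is used.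

**13 back to 12.** The bond B1–O is cut. It is the only heteroatom bond of the macrocycle, and in the open form 12 B1 carries fluorine with formyl groups ortho and para, which is the pattern that addition–elimination needs. Cutting a chain C–C bond instead would leave the hindered diaryl ether to be made intermolecularly on an electron-rich ring, and would leave functional groups in the chain to be erased. In 12 the nucleophile is a free, symmetric resorcinol, so either oxygen gives 13. The forward reaction has only one selectivity problem, ring closure against chain growth.

**12 back to 11.** Here only masking groups are removed. The ring A oxygens are carried as methoxymethyl ethers and the B4 formyl group as a cyclic acetal, so that one treatment with aqueous acid releases 12 from 11. Methyl ethers on ring A were not used: their Lewis-acid cleavage would have to run in the presence of two electron-poor formyl groups, which such reagents convert into geminal dihalides.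

**11 back to 5 and 9.** The bond B6–C1 is cut to give the aryl bromide 9 and the terminal alkene 5. Hydroboration of 5 and palladium-catalysed sp3–sp2 coupling join them. The bromine stands at the right carbon in the commercial aldehyde 6, and the coupling delivers the saturated chain directly. An alkyne coupling at the same bond would require a hydrogenation next to a free formyl group and a separately built alkyne arm.

**9 back to 7 and 6.** The bond from B2 to its formyl carbon is cut. The proton ortho to fluorine in acetal 7 is the most acidic one of the ring, and an amide base removes it without touching the bromine. The aryllithium 8 is then formylated. This is done before the chain is attached, because the bromine adds to the acidity of that proton and because the arm would later offer a competing acidic site between its two oxygens. Acetal 7 comes from 6 in one step.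

**5 back to 2 and 3.** The bond A3–C14 is cut in the same way. The symmetric diene 3 contains all fourteen chain carbons with a reactive end on each side, so the chain needs no construction. The cost is a statistical monofunctionalisation, met by an excess of 3 that is recovered. Bromide 2 is the bis-acetal of the commercial resorcinol 1.

## Alternatives that were turned down

**Alternative 1:** Ring A itself is disconnected. The forward key step irradiates the diazoketone A2, whose chain ends in ring B bearing an ethynyl ether at B1. Wolff rearrangement (forming A3–A4) gives a vinylketene that adds to the tethered ynol ether. Cyclobutenone opening and six-electron closure then complete ring A and the macrocycle in one operation (bonds A1–A6, A4–A5, A1–A2), giving the ring B dimethyl ether A1.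
- For it: four bonds and two rings form at once, the meta relationship of A1–OH and the ether oxygen follows from the polarity of ketene and ynol ether, and A1–OH appears at the right oxidation level.
- Against it: the decisive [2+2] event must occur across a fourteen-carbon tether, where a short-lived vinylketene is more likely to dimerise or be trapped. A2 combines a diazoketone with a thermally labile, electron-rich aryl ethynyl ether, each needing several steps to install at opposite chain ends. Two methyl ethers on ring B must still be cleaved afterwards.
- Comparison: it is stronger in bond economy of the key step and needs no oxidation after ring closure. The chosen route offers in its place two purchased arenes, robust intermediates, and a ring closure of a well-established type whose precursor 12 is reached in six steps.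

**Alternative 2:** The chain is cut at C2–C3 and C12–C13. The dilithium bis-acetylide of the diethynyl diaryl ether A4 is alkylated twice by 1,10-diiododecane A5, the second alkylation closing the ring to the diyne A3. Hydrogenation and cleavage of three methyl ethers would follow.
- For it: the diaryl ether exists before the macrocyclisation, the strap is a cheap symmetric reagent, and the late hydrogenation meets no reducible group other than the alkynes.
- Against it: the first alkylation is intermolecular and the second intramolecular, so no single concentration suits both, and chain growth and double capping by A5 compete. Aryl acetylides alkylate sluggishly with primary iodides and favour elimination. The hindered ether at B1 of an electron-rich ring must still be made for A4, so the central difficulty of the target is moved, not solved.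
- Comparison: it is equal or better in avoiding an oxidation on the finished macrocycle. The chosen route forms the difficult ether bond and the ring in the same step, and it does so by the activation that the substitution pattern of ring B provides.

**Alternative 3:** Ring B is disconnected. The forward key step is an intramolecular Horner–Wadsworth–Emmons reaction of the α-aryloxy β-ketophosphonate A7 with its chain aldehyde, giving the macrocyclic α-aryloxy enone A6 with the B1=B6 double bond. Ring B would then be completed by conjugate addition of a two-carbon ester donor at B6, Claisen-type closure from the methyl ketone, decarboxylation and dehydrogenation to the resorcinol.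
- For it: phosphonate olefinations are among the most dependable macrocyclisations, the ether oxygen is attached to an sp3 carbon early and without hindrance, and the B2 and B4 oxygens arise at the carbonyl level without a Dakin step.
- Against it: after ring closure there is a long sequence on the macrocycle (conjugate addition to an α-oxygenated, β-substituted enone, cyclisation, decarboxylation, aromatisation and demethylation). The dehydrogenation of an α-aryloxy cyclohexanedione is harsh and may expel the aryloxide.
- Comparison: its ring closure is at least as secure as the one chosen. The chosen route keeps the work after ring closure to a single operation and buys ring B as an arene.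

Key step: step 7

## Route

Assumption: 1, 3 and 6 are taken as commercially available; the target is achiral, so no compound of the route needs a stereodescriptor.

Step 1
Reactants: 1 5-bromobenzene-1,3-diol
Product: 2 1-bromo-3,5-bis(methoxymethoxy)benzene
Conditions: NaH, DMF, 0 °C; MOMCl, 0 °C → rt
Reagents that add atoms: chloromethyl methyl ether (MOMCl), COCCl
Why: Williamson-type O-alkylation of both phenoxides with the reactive α-chloro ether; the methoxymethyl acetals tolerate the borane, aqueous phosphate and palladium of the later steps and fall in step 6 in the same acid that opens the dioxolane.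

Step 2
Reactants: 3 tetradeca-1,13-diene; 2 1-bromo-3,5-bis(methoxymethoxy)benzene
Product: 5 1,3-bis(methoxymethoxy)-5-(tetradec-13-en-1-yl)benzene, via B-(tetradec-13-enyl)-9-BBN 4 (not isolated)
Conditions: 3 (4 equiv), 9-BBN-H, THF, 0 °C → rt; then 2, Pd(dppf)Cl2 (cat.), 3 M aq K3PO4, DMF, 50 °C
Reagents that add atoms: none
Why: Anti-Markovnikov hydroboration of one terminal alkene followed by B-alkyl Suzuki–Miyaura coupling joins C14 to A3; the excess of the symmetric diene keeps double functionalisation statistically small, and unreacted 3 is recovered as the least polar fraction.

Step 3
Reactants: 6 3-bromo-4-fluorobenzaldehyde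
Product: 7 2-(3-bromo-4-fluorophenyl)-1,3-dioxolane
Conditions: HOCH2CH2OH, TsOH·H2O (cat.), toluene, reflux, Dean–Stark
Reagents that add atoms: ethylene glycol, OCCO
Why: Acid-catalysed acetalisation driven by azeotropic removal of water; the dioxolane shields the formyl group from the amide base of step 4 and keeps the fluoride unactivated until step 6.

Step 4
Reactants: 7 2-(3-bromo-4-fluorophenyl)-1,3-dioxolane
Product: 9 3-bromo-5-(1,3-dioxolan-2-yl)-2-fluorobenzaldehyde, via aryllithium 8 (not isolated)
Conditions: LiN(iPr)2, THF, −78 °C; DMF, −78 → −20 °C; aq NH4Cl
Reagents that add atoms: N,N-dimethylformamide, CN(C)C=O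
Why: Directed ortho-metalation: the amide base removes the most acidic ring proton, the one ortho to fluorine and not flanked by bromine, without bromine–lithium exchange, and the aryllithium 8 is formylated by the formamide (Bouveault-type formylation); holding −78 °C until the electrophile is added prevents loss of LiF to an aryne and migration of bromine.

Step 5
Reactants: 5 1,3-bis(methoxymethoxy)-5-(tetradec-13-en-1-yl)benzene; 9 3-bromo-5-(1,3-dioxolan-2-yl)-2-fluorobenzaldehyde
Product: 11 3-{14-[3,5-bis(methoxymethoxy)phenyl]tetradecyl}-5-(1,3-dioxolan-2-yl)-2-fluorobenzaldehyde, via arm alkylborane 10 (not isolated)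
Conditions: 5, 9-BBN-H, THF, 0 °C → rt; then 3 M aq K3PO4; then 9, Pd(dppf)Cl2 (cat.), DMF, rt → 45 °C
Reagents that add atoms: none
Why: Anti-Markovnikov hydroboration of 5 and B-alkyl Suzuki–Miyaura coupling at the C–Br bond of 9, which adds readily to zerovalent palladium because the ring is electron-poor; the aqueous phosphate destroys residual B–H before the aldehyde is added, a single ortho formyl group does not make the fluoride labile to aqueous base at 45 °C, and both kinds of acetal are base-stable.

Step 6
Reactants: 11 3-{14-[3,5-bis(methoxymethoxy)phenyl]tetradecyl}-5-(1,3-dioxolan-2-yl)-2-fluorobenzaldehyde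
Product: 12 4-fluoro-5-[14-(3,5-dihydroxyphenyl)tetradecyl]benzene-1,3-dicarbaldehyde
Conditions: 3 M aq HCl, THF, 45 °C
Reagents that add atoms: water, O
Why: Acid-catalysed hydrolysis of three acetals in one operation, the two aryl methoxymethyl ethers and the dioxolane, with water supplying the oxygen of the B4 formyl group; aryl fluoride and formyl groups are inert to aqueous acid, and without base the phenols do not attack B1, so 12 can be purified and stored.

Step 7
Reactants: 12 4-fluoro-5-[14-(3,5-dihydroxyphenyl)tetradecyl]benzene-1,3-dicarbaldehyde
Product: 13 macrocyclic diaryl ether dialdehyde (ring A with free OH at A1 and chain at A3, its A5 oxygen bonded to B1; ring B with formyl groups at B2 and B4 and the chain at B6)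
Conditions: Cs2CO3 (3 equiv), 4 Å MS, DMSO, 50 °C, Ar; 12 added by syringe pump over 12 h (final 1 mM); then dilute aq HCl
Reagents that add atoms: none
Why: The cesium resorcinolate of 12 adds to B1 to give a Meisenheimer anion whose charge is spread onto the oxygens of the ortho (B2) and para (B4) formyl groups, and fluoride then leaves; addition is rate-limiting, which is why fluoride is the best leaving group here. The closest known reaction type is the intramolecular nucleophilic aromatic substitution of activated aryl fluorides by phenoxides, used for macrocyclic diaryl ethers. The 20-membered ring closes by head-to-tail O-arylation: the oxygen attacks a ring carbon of the new macrocycle while fluoride departs outside it, and the flexible fourteen-carbon tether adds no strain, so only the entropic cost has to be met. No stereocenter is formed and 13 is achiral. Ring closure must outrun intermolecular substitution, which is secured by slow addition into a large volume so that the stationary concentration of unreacted 12 stays far below 1 mM. O-arylation rather than C-attack of the ambident resorcinolate is expected from the hard aryl fluoride electrophile, the dipolar aprotic solvent and the cesium counterion. Site selectivity needs no control, since B1 carries the only fluoride and the two ring A oxygens are equivalent; the product phenoxide has no fluoride left and could only attack fresh 12. DMSO is chosen over an amide solvent because at this dilution traces of secondary amine from an amide solvent would compete for the doubly activated fluoride; the formyl groups are not enolisable and the dry carbonate gives no Cannizzaro reaction.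

Step 8
Reactants: 13 macrocyclic diaryl ether dialdehyde
Product: 15 target macrocycle (OH at A1, B2 and B4), via bis-formate 14 (not isolated)
Conditions: mCPBA (3 equiv), CH2Cl2, 0 °C → rt; aq Na2S2O3 wash; then HCl (cat.), MeOH, rt, Ar
Reagents that add atoms: 3-chloroperoxybenzoic acid (mCPBA), OOC(=O)c1cccc(Cl)c1
Why: Dakin-type oxidation in its peracid (Baeyer–Villiger) form: the peracid adds to each formyl group and the ipso carbon, ortho (B2) or para (B4) to the ether oxygen, migrates to oxygen to give the bis-formate 14, which acid-catalysed methanolysis cleaves. The oxidant is removed before the formates are opened, and the cleavage is run in acid under argon, so that the electron-rich ring B is never exposed to oxidant or to air in base.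

## Compound list

1 | 5-bromobenzene-1,3-diol | Oc1cc(O)cc(Br)c1 | starting material
2 | 1-bromo-3,5-bis(methoxymethoxy)benzene | COCOc1cc(OCOC)cc(Br)c1 | intermediate
3 | tetradeca-1,13-diene | C=CCCCCCCCCCCCC=C | starting material
4 | 9-(tetradec-13-en-1-yl)-9-borabicyclo[3.3.1]nonane | C=CCCCCCCCCCCCCB1C2CCCC1CCC2 | intermediate (not isolated)
5 | 1,3-bis(methoxymethoxy)-5-(tetradec-13-en-1-yl)benzene | C=CCCCCCCCCCCCCc1cc(OCOC)cc(OCOC)c1 | intermediate
6 | 3-bromo-4-fluorobenzaldehyde | O=Cc1ccc(F)c(Br)c1 | starting material
7 | 2-(3-bromo-4-fluorophenyl)-1,3-dioxolane | Fc1ccc(cc1Br)C1OCCO1 | intermediate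
8 | [3-bromo-5-(1,3-dioxolan-2-yl)-2-fluorophenyl]lithium | [Li]c1cc(cc(Br)c1F)C1OCCO1 | intermediate (not isolated)
9 | 3-bromo-5-(1,3-dioxolan-2-yl)-2-fluorobenzaldehyde | O=Cc1cc(cc(Br)c1F)C1OCCO1 | intermediate
10 | 9-{14-[3,5-bis(methoxymethoxy)phenyl]tetradecyl}-9-borabicyclo[3.3.1]nonane | COCOc1cc(CCCCCCCCCCCCCCB2C3CCCC2CCC3)cc(OCOC)c1 | intermediate (not isolated)
11 | 3-{14-[3,5-bis(methoxymethoxy)phenyl]tetradecyl}-5-(1,3-dioxolan-2-yl)-2-fluorobenzaldehyde | COCOc1cc(CCCCCCCCCCCCCCc2cc(cc(C=O)c2F)C2OCCO2)cc(OCOC)c1 | intermediate
12 | 4-fluoro-5-[14-(3,5-dihydroxyphenyl)tetradecyl]benzene-1,3-dicarbaldehyde | Fc1c(C=O)cc(C=O)cc1CCCCCCCCCCCCCCc1cc(O)cc(O)c1 | intermediate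
13 | macrocyclic diaryl ether dialdehyde (OH at A1, formyl at B2 and B4) | Oc1cc2cc(c1)Oc1c(C=O)cc(C=O)cc1CCCCCCCCCCCCCC2 | intermediate
14 | macrocyclic bis-formate (formyloxy at B2 and B4, OH at A1) | Oc1cc2cc(c1)Oc1c(OC=O)cc(OC=O)cc1CCCCCCCCCCCCCC2 | intermediate (not isolated)
15 | target macrocycle (OH at A1, B2 and B4) | Oc1cc2cc(c1)Oc1c(O)cc(O)cc1CCCCCCCCCCCCCC2 | target

## Step count and least certain steps

Total step count: 8. Longest linear sequence: 6 steps (steps 3, 4, 5, 6, 7, 8 from 6, or equally steps 1, 2, 5, 6, 7, 8 from 1).

**Step 7 (key step).**
- What may go wrong: intermolecular substitution can outrun ring closure, giving linear and cyclic oligomers, because a 20-membered ring has only a modest effective molarity. The resorcinolate may also add through carbon to a formyl group of another molecule.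
- Fallback: the ring is closed at the B6–C1 bond instead, after the ether has been made intermolecularly. It sets out from 5 and 9 and rejoins the route at 13.
 - Methanolic HCl would remove the methoxymethyl groups of 5 to give 5-(tetradec-13-en-1-yl)benzene-1,3-diol F1.
 - An excess of F1 with 9 and K2CO3 in DMSO at 90 °C would displace the fluoride, activated by the ortho formyl group, to give 3-bromo-5-(1,3-dioxolan-2-yl)-2-[3-hydroxy-5-(tetradec-13-en-1-yl)phenoxy]benzaldehyde F2.
 - Acetalisation of the formyl group (ethylene glycol, TsOH) would give 3-{[2-bromo-4,6-bis(1,3-dioxolan-2-yl)phenyl]oxy}-5-(tetradec-13-en-1-yl)phenol F3.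
 - Hydroboration with excess 9-BBN-H would give the alkylborane of F3 with the phenol held as its 9-BBN borinate F4. Without isolation this would be cyclised by intramolecular B-alkyl Suzuki–Miyaura coupling (Pd(dppf)Cl2, aq K3PO4, THF–DMF, high dilution) to the macrocyclic bis-dioxolane of 13 F5.
 - Aqueous HCl in THF would then release 13.

**Step 8.**
- What may go wrong: hydride may migrate in place of the aryl group in the peracid adduct, giving carboxylic acids. Ring B still carries a second acceptor at the first oxidation, and the ether oxygen is twisted out of conjugation by its two ortho neighbours. Ring A with its free hydroxyl may also be attacked by the peracid.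
- Fallback: the migrating-group competition is removed by oxidising methyl ketones, which have no hydride to shift. It sets out from 13 and rejoins at 15.
 - Excess MeMgBr in THF would give the bis(1-hydroxyethyl) analogue of 13 (mixture of diastereomers) F6.
 - MnO2 in CH2Cl2 would give the 2,4-diacetyl analogue of 13 F7.
 - Baeyer–Villiger oxidation with mCPBA, in which aryl migrates in preference to methyl, would give the B2,B4-diacetate of 15 F8.
 - Acid-catalysed methanolysis would give 15.

**Step 6.**
- What may go wrong: once freed, the resorcinol ring may undergo acid-promoted hydroxyalkylation by the released formaldehyde or by the formyl groups of a second molecule. Cleavage of the aryl methoxymethyl ethers may also be incomplete under conditions mild enough to avoid this.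
- Fallback: the ring A oxygens are unmasked before any aldehyde is in the molecule. It sets out from 5 and 9 and rejoins at 12.
 - The diol F1 (made from 5 as described under step 7) would be hydroborated with excess 9-BBN-H to the alkylborane of F1 with both phenols held as 9-BBN borinates F9.
 - Coupling with 9 (Pd(dppf)Cl2, aq K3PO4, THF–DMF, at most 45 °C) would give 3-[14-(3,5-dihydroxyphenyl)tetradecyl]-5-(1,3-dioxolan-2-yl)-2-fluorobenzaldehyde F10.
 - The single dioxolane of F10 would be opened by dilute aqueous HCl in THF at room temperature, where no formaldehyde is formed, to give 12.

**Step 5.**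
- What may go wrong: the free formyl group of 9 may be reduced by residual B–H or by β-hydride transfer from the alkylborane. The fluoride ortho to it may also be slowly displaced by hydroxide during the coupling.
- Fallback: the formyl group is masked first. It sets out from 9 and rejoins at 12.
 - Acetalisation of 9 (ethylene glycol, TsOH) would give 2,2'-(5-bromo-4-fluoro-1,3-phenylene)bis(1,3-dioxolane) F11, whose fluoride is no longer activated.
 - Coupling with the borane 10, made from 5 as in step 5, would give 2,2'-(5-{14-[3,5-bis(methoxymethoxy)phenyl]tetradecyl}-4-fluoro-1,3-phenylene)bis(1,3-dioxolane) F12.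
 - The conditions of step 6 would convert F12 into 12.

## Further compounds

F1 | step 7 | 5-(tetradec-13-en-1-yl)benzene-1,3-diol | C=CCCCCCCCCCCCCc1cc(O)cc(O)c1
F2 | step 7 | 3-bromo-5-(1,3-dioxolan-2-yl)-2-[3-hydroxy-5-(tetradec-13-en-1-yl)phenoxy]benzaldehyde | C=CCCCCCCCCCCCCc1cc(O)cc(Oc2c(Br)cc(cc2C=O)C2OCCO2)c1
F3 | step 7 | 3-{[2-bromo-4,6-bis(1,3-dioxolan-2-yl)phenyl]oxy}-5-(tetradec-13-en-1-yl)phenol | C=CCCCCCCCCCCCCc1cc(O)cc(Oc2c(Br)cc(cc2C2OCCO2)C2OCCO2)c1
F4 | step 7 | alkylborane of F3 with the phenol as its 9-BBN borinate | c1(CCCCCCCCCCCCCCB2C3CCCC2CCC3)cc(OB2C3CCCC2CCC3)cc(Oc2c(Br)cc(cc2C2OCCO2)C2OCCO2)c1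
F5 | step 7 | macrocyclic bis-dioxolane of 13 | Oc1cc2cc(c1)Oc1c(C3OCCO3)cc(C3OCCO3)cc1CCCCCCCCCCCCCC2
F6 | step 8 | bis(1-hydroxyethyl) analogue of 13 (mixture of diastereomers) | Oc1cc2cc(c1)Oc1c(C(C)O)cc(C(C)O)cc1CCCCCCCCCCCCCC2
F7 | step 8 | 2,4-diacetyl analogue of 13 | Oc1cc2cc(c1)Oc1c(C(C)=O)cc(C(C)=O)cc1CCCCCCCCCCCCCC2
F8 | step 8 | B2,B4-diacetate of 15 | Oc1cc2cc(c1)Oc1c(OC(C)=O)cc(OC(C)=O)cc1CCCCCCCCCCCCCC2
F9 | step 6 | alkylborane of F1 with both phenols as 9-BBN borinates | c1(CCCCCCCCCCCCCCB2C3CCCC2CCC3)cc(OB2C3CCCC2CCC3)cc(OB2C3CCCC2CCC3)c1
F10 | step 6 | 3-[14-(3,5-dihydroxyphenyl)tetradecyl]-5-(1,3-dioxolan-2-yl)-2-fluorobenzaldehyde | Oc1cc(CCCCCCCCCCCCCCc2cc(cc(C=O)c2F)C2OCCO2)cc(O)c1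
F11 | step 5 | 2,2'-(5-bromo-4-fluoro-1,3-phenylene)bis(1,3-dioxolane) | Fc1c(Br)cc(cc1C1OCCO1)C1OCCO1
F12 | step 5 | 2,2'-(5-{14-[3,5-bis(methoxymethoxy)phenyl]tetradecyl}-4-fluoro-1,3-phenylene)bis(1,3-dioxolane) | COCOc1cc(CCCCCCCCCCCCCCc2cc(cc(C3OCCO3)c2F)C2OCCO2)cc(OCOC)c1
A1 | alternative 1 | ring B di-O-methyl ether of the target | Oc1cc2cc(c1)Oc1c(OC)cc(OC)cc1CCCCCCCCCCCCCC2
A2 | alternative 1 | 1-diazo-3-methylene-17-[2-(ethynyloxy)-3,5-dimethoxyphenyl]heptadecan-2-one | [N-]=[N+]=CC(=O)C(=C)CCCCCCCCCCCCCCc1cc(OC)cc(OC)c1OC#C
A3 | alternative 2 | 20-membered diyne with triple bonds at C1–C2 and C13–C14 | COc1cc2cc(c1)Oc1c(OC)cc(OC)cc1C#CCCCCCCCCCCC#C2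
A4 | alternative 2 | 1-ethynyl-2-(3-ethynyl-5-methoxyphenoxy)-3,5-dimethoxybenzene | COc1cc(C#C)cc(Oc2c(OC)cc(OC)cc2C#C)c1
A5 | alternative 2 | 1,10-diiododecane | ICCCCCCCCCCI
A6 | alternative 3 | 20-membered (Z)-α-aryloxy enone | COc1cc2cc(c1)O/C(C(C)=O)=C\CCCCCCCCCCCCCC2
A7 | alternative 3 | diethyl {1-[3-methoxy-5-(15-oxopentadecyl)phenoxy]-2-oxopropyl}phosphonate | COc1cc(CCCCCCCCCCCCCCC=O)cc(OC(C(C)=O)P(=O)(OCC)OCC)c1
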